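**Assumptions.** (R)-Benzyl glycidyl ether is taken as the cheap, purchased chiral building block. The aryl Grignard made in situ in step 10 is not counted as a step. Lignan numbering is used: C7/C7' are the benzylic carbons, C8/C8' the ring CH carbons, C9/C9' the CH2–O carbons.

## Retrosynthetic overview

1. Target ⇐ global O-debenzylation ⇐ C7–aryl bond: Felkin–Anh addition of an aryl Grignard to a tetrahydrofuran-3-carbaldehyde, itself from ozonolysis of a 4-alkenyl group.
2. Tetrahydrofuran ring (the only ring of the target, formed second) ⇐ acid-mediated 5-exo closure of C9–OH onto the C7' benzylic cation of a triol ⇐ LiAlH4 reduction of a trans aldol adduct of a β-alkenyl-γ-butyrolactone with 3,4-bis(benzyloxy)benzaldehyde.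
3. β-Alkenyl-γ-butyrolactone (temporary ring, formed first; C8 stereocentre and the C8–C8' bond) ⇐ Johnson–Claisen [3,3]-sigmatropic rearrangement of an (R,E)-allylic alcohol with 1,3-chirality transfer.
4. Allylic alcohol ⇐ cross-metathesis ⇐ vinyl carbinol ⇐ (R)-benzyl glycidyl ether, the single source of chirality.

## Forward route

**Step 1**
Reactants: 1, (R)-benzyl glycidyl ether [(R)-2-[(benzyloxy)methyl]oxirane]
Product: 2, (R)-1-(benzyloxy)but-3-en-2-ol
Conditions: Me3S+ I− (3.5 equiv), n-BuLi (3.4 equiv), THF, −10 °C → rt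
Reagents that add atoms: trimethylsulfonium iodide, C[S+](C)C.[I-] (one CH2)
Why: Dimethylsulfonium methylide opens the epoxide at its CH2 terminus and a second ylide equivalent eliminates Me2S to give the one-carbon-homologated allylic alcohol; the stereocentre is not touched.

**Step 2**
Reactants: 2; 3, (Z)-but-2-ene-1,4-diyl diacetate (3 equiv)
Product: 4, (R,E)-5-(benzyloxy)-4-hydroxypent-2-en-1-yl acetate
Conditions: Hoveyda–Grubbs II (3 mol %), CH2Cl2, 40 °C; E isomer purified
Reagents that add atoms: none (new atoms come from 3)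
Why: Olefin cross-metathesis of a secondary allylic alcohol with a symmetrical internal olefin gives the E-1,2-disubstituted alkene under thermodynamic control; the carbinol centre is unaffected.

**Step 3 (key step)**
Reactants: 4; 5, triethyl orthoacetate (6 equiv)
Product: 6, ethyl (S,E)-3-(acetoxymethyl)-6-(benzyloxy)hex-4-enoate
Conditions: MeC(OEt)3, EtCO2H (10 mol %), 140 °C, EtOH distilled off
Reagents that add atoms: none (new atoms come from 5)
Why: Johnson–Claisen [3,3]-sigmatropic rearrangement through a chair transition state with CH2OBn equatorial forms the C8–C8' bond suprafacially across the E-alkene, so the (R)-carbinol chirality is transferred completely to the new C–C stereocentre (target C8).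

**Step 4**
Reactants: 6
Product: 7, (S)-4-[(E)-3-(benzyloxy)prop-1-en-1-yl]oxolan-2-one
Conditions: K2CO3, MeOH, rt; then Amberlyst-15, CH2Cl2
Reagents that add atoms: none
Why: Acetate methanolysis frees the primary alcohol, which lactonises onto the ester; the stereocentre has no acidic hydrogen and cannot epimerise.

**Step 5**
Reactants: 7; 8, 3,4-bis(benzyloxy)benzaldehyde
Product: 9, (3S,4R)-3-{[3,4-bis(benzyloxy)phenyl](hydroxy)methyl}-4-[(E)-3-(benzyloxy)prop-1-en-1-yl]oxolan-2-one (trans lactone; both carbinol epimers)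
Conditions: LDA (1.15 equiv), THF, −78 °C; then 8, −78 °C; AcOH quench at −78 °C
Reagents that add atoms: none (new atoms come from 8)
Why: Aldol addition of the lactone lithium enolate occurs anti to the C4 alkenyl group, giving the 3,4-trans lactone and setting target C8'; the carbinol configuration is irrelevant because it is ionised in step 7.

**Step 6**
Reactants: 9
Product: 10, (2R,3R)-2-{[3,4-bis(benzyloxy)phenyl](hydroxy)methyl}-3-[(E)-3-(benzyloxy)prop-1-en-1-yl]butane-1,4-diol (carbinol epimers)
Conditions: LiAlH4, THF, 0 °C; Rochelle salt work-up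
Reagents that add atoms: none
Why: Hydride reduction opens the lactone to the 1,4-diol without touching the benzyl ethers, the alkene or the stereocentres.

**Step 7**
Reactants: 10
Product: 11, [(2S,3R,4R)-2-[3,4-bis(benzyloxy)phenyl]-4-[(E)-3-(benzyloxy)prop-1-en-1-yl]oxolan-3-yl]methanol
Conditions: p-TsOH·H2O (10 mol %), CH2Cl2, 0 °C → rt
Reagents that add atoms: none
Why: SN1 cycloetherification: both carbinol epimers give the same p-alkoxybenzyl cation, which the C9 hydroxyl traps 5-exo (the other primary OH could only form an oxetane), placing the aryl group trans to the adjacent CH2OH and setting C7'.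

**Step 8**
Reactants: 11
Product: 12, (2S,3R,4R)-2-[3,4-bis(benzyloxy)phenyl]-3-[(benzyloxy)methyl]-4-[(E)-3-(benzyloxy)prop-1-en-1-yl]oxolane
Conditions: NaH, BnBr, Bu4NI (cat.), THF–DMF, 0 °C → rt
Reagents that add atoms: benzyl bromide, BrCc1ccccc1
Why: Williamson etherification caps the C9' hydroxyl so that it cannot form a lactol or a magnesium alkoxide chelate with the aldehyde in steps 9–10.

**Step 9**
Reactants: 12
Product: 13, (3R,4R,5S)-5-[3,4-bis(benzyloxy)phenyl]-4-[(benzyloxy)methyl]oxolane-3-carbaldehyde (used crude)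
Conditions: O3, CH2Cl2–MeOH, NaHCO3, −78 °C (Sudan III end-point); then Me2S, −78 °C → rt
Reagents that add atoms: ozone, [O-][O+]=O
Why: Ozonolysis with reductive work-up cleaves the only alkene (the dye end-point protects the electron-rich arenes) and releases the C7 aldehyde, losing benzyloxyacetaldehyde.

**Step 10**
Reactants: 13; 14, 1-(benzyloxy)-4-bromo-2-methoxybenzene
Product: 15, (R)-[4-(benzyloxy)-3-methoxyphenyl]{(3R,4R,5S)-5-[3,4-bis(benzyloxy)phenyl]-4-[(benzyloxy)methyl]oxolan-3-yl}methanol
Conditions: 14, Mg, THF (→ ArMgBr, 3 equiv); then 13, THF, −78 °C; NH4Cl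
Reagents that add atoms: none (aryl group comes from 14)
Why: Grignard addition under Felkin–Anh control: the aryl attacks anti to the branched ring carbon C8' with the carbonyl oxygen on the C9 side, which is also the sense predicted by a β-chelate to the ring oxygen, giving the (7R) carbinol.

**Step 11**
Reactants: 15
Product: 16, target
Conditions: H2 (1 atm), 10% Pd/C, EtOAc–MeOH, rt, neutral, stopped at full debenzylation
Reagents that add atoms: none
Why: Hydrogenolysis removes the three aryl benzyl ethers and the primary benzyl ether; under neutral room-temperature conditions these cleave faster than the benzylic C7–OH and C7'–O bonds.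

## Compound list

1 | (R)-benzyl glycidyl ether | C1O[C@H]1COCc2ccccc2 | starting material
2 | (R)-1-(benzyloxy)but-3-en-2-ol | C=C[C@@H](O)COCc1ccccc1 | intermediate
3 | (Z)-but-2-ene-1,4-diyl diacetate | CC(=O)OC/C=C\COC(C)=O | starting material
4 | (R,E)-5-(benzyloxy)-4-hydroxypent-2-en-1-yl acetate | CC(=O)OC/C=C/[C@@H](O)COCc1ccccc1 | intermediate
5 | triethyl orthoacetate | CC(OCC)(OCC)OCC | starting material
6 | ethyl (S,E)-3-(acetoxymethyl)-6-(benzyloxy)hex-4-enoate | CCOC(=O)C[C@H](COC(C)=O)/C=C/COCc1ccccc1 | intermediate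
7 | (S)-4-[(E)-3-(benzyloxy)prop-1-en-1-yl]oxolan-2-one | O=C1C[C@@H](/C=C/COCc2ccccc2)CO1 | intermediate
8 | 3,4-bis(benzyloxy)benzaldehyde | O=Cc1ccc(OCc2ccccc2)c(OCc2ccccc2)c1 | starting material
9 | (3S,4R)-3-{[3,4-bis(benzyloxy)phenyl](hydroxy)methyl}-4-[(E)-3-(benzyloxy)prop-1-en-1-yl]oxolan-2-one (carbinol epimers) | O=C1[C@H](C(O)c2ccc(OCc3ccccc3)c(OCc3ccccc3)c2)[C@@H](/C=C/COCc2ccccc2)CO1 | intermediate
10 | (2R,3R)-2-{[3,4-bis(benzyloxy)phenyl](hydroxy)methyl}-3-[(E)-3-(benzyloxy)prop-1-en-1-yl]butane-1,4-diol (carbinol epimers) | OC[C@H](C(O)c1ccc(OCc2ccccc2)c(OCc2ccccc2)c1)[C@@H](/C=C/COCc1ccccc1)CO | intermediate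
11 | [(2S,3R,4R)-2-[3,4-bis(benzyloxy)phenyl]-4-[(E)-3-(benzyloxy)prop-1-en-1-yl]oxolan-3-yl]methanol | C(OCc1ccccc1)/C=C/[C@H]1CO[C@H](c2ccc(OCc3ccccc3)c(OCc3ccccc3)c2)[C@H]1CO | intermediate
12 | (2S,3R,4R)-2-[3,4-bis(benzyloxy)phenyl]-3-[(benzyloxy)methyl]-4-[(E)-3-(benzyloxy)prop-1-en-1-yl]oxolane | C(OCc1ccccc1)/C=C/[C@H]1CO[C@H](c2ccc(OCc3ccccc3)c(OCc3ccccc3)c2)[C@H]1COCc1ccccc1 | intermediate
13 | (3R,4R,5S)-5-[3,4-bis(benzyloxy)phenyl]-4-[(benzyloxy)methyl]oxolane-3-carbaldehyde | O=C[C@H]1CO[C@H](c2ccc(OCc3ccccc3)c(OCc3ccccc3)c2)[C@H]1COCc1ccccc1 | intermediate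
14 | 1-(benzyloxy)-4-bromo-2-methoxybenzene | COc1cc(Br)ccc1OCc1ccccc1 | starting material
15 | (R)-[4-(benzyloxy)-3-methoxyphenyl]{(3R,4R,5S)-5-[3,4-bis(benzyloxy)phenyl]-4-[(benzyloxy)methyl]oxolan-3-yl}methanol | COc1cc([C@H](O)[C@H]2CO[C@H](c3ccc(OCc4ccccc4)c(OCc4ccccc4)c3)[C@H]2COCc2ccccc2)ccc1OCc1ccccc1 | intermediate
16 | 4-[(2S,3R,4R)-4-[(R)-hydroxy(4-hydroxy-3-methoxyphenyl)methyl]-3-(hydroxymethyl)oxolan-2-yl]benzene-1,2-diol | COc1cc([C@H](O)[C@H]2CO[C@H](c3ccc(O)c(O)c3)[C@H]2CO)ccc1O | target

## Summary

Total steps: 11. Longest linear sequence: 11 (from 1).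

Three steps most likely to fail, each with a fallback:

1. **Step 10 (with the crude aldehyde from step 9).** The cis-aldehyde 13 can epimerise at C8 and the Felkin selectivity at C7 may be only moderate. Fallback: set C7 at the ketone level instead. Oxidise the C7 epimer mixture of 15 to the aryl ketone (Dess–Martin), reduce it with hydride (L-Selectride or Zn(BH4)2), and if the reduction favours 7S, invert by Mitsunobu esterification (p-nitrobenzoic acid, DIAD, PPh3) and methanolysis.

2. **Step 11.** Hydrogenolysis could over-reduce the electron-rich benzylic C7–OH or open the 2-aryl tetrahydrofuran. Fallback: switch the whole protecting-group plan to silyl ethers and finish with buffered TBAF/AcOH instead of hydrogenolysis. This means 3,4-bis(TBSO)benzaldehyde in step 5, TBSCl in step 8 and the TBS ether of 4-bromo-2-methoxyphenol in step 10.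

3. **Step 2.** Cross-metathesis may give incomplete E-selectivity, and any Z-isomer of 4 leads to the enantiomer of 6 in the Claisen step, eroding the enantiomeric ratio. Fallback: build 4 with fixed E-geometry by olefination instead. Start from (S)-glyceraldehyde acetonide (from L-ascorbic acid): Ph3P=CHCO2Et, DIBAL, Ac2O, aqueous AcOH to remove the acetonide, then Bu2SnO/BnBr for selective primary benzylation.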